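**Plan**

Plan numbering: ring A = C1–C2–C3–C4–C5–C10, ring B = C5–C6–C7–C8–C9–C10; C3 carries the 2-methylbutanoate, C4 the methyl and the acetate, C10 the angular methyl, C8 the ketone, C7 the isopropylidene.
Retrosynthetic cuts, in order: C7=CMe2 (aldol/dehydration), the two acyl groups, C4–O (enolate hydroxylation), C5–H (Birch reduction), C4–CH3 (cross-coupling), then ring B at C5–C6 and C10–C9 in one cycloaddition.
Enabling feature: in ring B the C8 carbonyl lies 1,3 to the methyl-bearing quaternary C10, and the C5–C10 bond is shared with a ring A oxygenated at C3/C4. Ring B is therefore the retron of a [4+2] between a 2-silyloxybutadiene (C6–C7–C8–C9) and the methyl-substituted C=C of 2-methoxy-5-methylbenzoquinone (ring A); the quinone carbonyl that becomes C1 is a temporary activator.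
Forward: diene (step 1); the cycloaddition closes ring B on preformed ring A (step 2); ring A is adjusted (C4 methyl, removal of the C1 oxygen, steps 3–6) and its stereocentres are set (steps 7–8); the esters follow (steps 9–10); the silyl enol ether kept from the cycloaddition directs the isopropylidene to C7 (steps 11–12).
Stereochemistry: C10 comes from the catalyst-controlled cycloaddition; C5 (trans fusion), C4 and C3 are relayed from C10 by Birch protonation, enolate hydroxylation anti to the C10 methyl, and axial hydride delivery; the side-chain centre comes from (R)-2-methylbutanoic acid. The ring-fusion centre of the cycloadduct is erased on purpose in step 3, so only the C10 configuration of the key step has to be right.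

Key step: step 2

Assumption: (S)-BINOL is written as the ligand antipode that gives the (4aR) quaternary centre of 4; the sense of induction of this chelated quinone has to be confirmed on 4, and (R)-BINOL, equally available, would replace it with no other change.

**Route**

Step 1
Reactants: 1 methyl vinyl ketone (but-3-en-2-one)
Product: 2 2-(triisopropylsilyloxy)buta-1,3-diene
Conditions: i-Pr3SiOTf (1.05 equiv), Et3N (1.2 equiv), Et2O, 0 °C → rt
Reagents that add atoms: triisopropylsilyl trifluoromethanesulfonate, CC(C)[Si](C(C)C)(C(C)C)OS(=O)(=O)C(F)(F)F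
Why: Soft enolisation of the methyl ketone with silyl triflate and amine (O-silylation of an enone to a 2-silyloxydiene) is standard and creates no stereocentre.

Step 2
Reactants: 2 2-(triisopropylsilyloxy)buta-1,3-diene; 3 2-methoxy-5-methyl-1,4-benzoquinone
Product: 4 (4aR,8aS)-2-methoxy-4a-methyl-6-(triisopropylsilyloxy)-4a,5,8,8a-tetrahydronaphthalene-1,4-dione (cis-fused cycloadduct)
Conditions: (S)-BINOL (0.2 equiv), TiCl2(Oi-Pr)2 (0.2 equiv), 4 Å molecular sieves, CH2Cl2, rt (catalyst formation, sieves filtered off); 2 (1.5 equiv), toluene, −40 → 0 °C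
Reagents that add atoms: none
Why: Lewis-acid-catalysed normal-demand [4+2] cycloaddition (asynchronous; the limiting Mukaiyama–Michael/ring-closure path leads to the same adduct), the closest known reaction type being the BINOL–TiCl2-catalysed Diels–Alder reaction of 2-alkoxy-1,4-benzoquinones with silyloxydienes. Ring B closes as a six-membered carbocycle by suprafacial addition of the diene termini C9 and C6 to the quinone C5=C6 bond (C10=C5 in plan numbering). The quaternary centre C10 is set by the catalyst, whose binaphtholate differentiates the two faces of the titanium-bound quinone; the C5 hydrogen ends up cis to the C10 methyl by suprafacial addition and is not carried further. Site selectivity between the two quinone alkenes is secured because the methoxy-bearing one is a deactivated vinylogous ester. Regioselectivity (the CH2 terminus next to the silyloxy carbon must bond to the methyl-bearing carbon) is secured by two-point binding of tetravalent titanium to the quinone C1 carbonyl oxygen and the neighbouring methoxy oxygen, which makes the methyl-bearing quinone C5 the β-carbon of the activated enone; this is the sense of the uncatalysed reaction and the opposite of that found with monodentate Lewis acids. Enantioface selectivity is the one selectivity without a safeguard in the substrate and rests on the catalyst alone.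

Step 3
Reactants: 4 (4aR,8aS)-2-methoxy-4a-methyl-6-(triisopropylsilyloxy)-4a,5,8,8a-tetrahydronaphthalene-1,4-dione
Product: 6 (4aR)-2-methoxy-4a-methyl-4-oxo-6-(triisopropylsilyloxy)-4,4a,5,8-tetrahydronaphthalen-1-yl trifluoromethanesulfonate, via potassium enolate 5 (not isolated)
Conditions: KN(SiMe3)2 (1.1 equiv), THF, −78 °C; then PhNTf2 (1.2 equiv), −78 → 0 °C
Reagents that add atoms: N-phenylbis(trifluoromethanesulfonimide), O=S(=O)(N(c1ccccc1)S(=O)(=O)C(F)(F)F)C(F)(F)F
Why: Ketone-to-enol-triflate conversion: the ring-fusion hydrogen at C5 (plan numbering) is the only acidic C–H of 4 (the C1 carbonyl has no α-hydrogen), so enolate formation and O-triflation at C4 are regiodefined, and the cis ring-fusion centre is removed on purpose.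

Step 4
Reactants: 6 (4aR)-2-methoxy-4a-methyl-4-oxo-6-(triisopropylsilyloxy)-4,4a,5,8-tetrahydronaphthalen-1-yl trifluoromethanesulfonate
Product: 7 (8aR)-3-methoxy-4,8a-dimethyl-7-(triisopropylsilyloxy)-8,8a-dihydronaphthalen-1(5H)-one
Conditions: MeZnCl (1.5 equiv), Pd(PPh3)4 (5 mol %), THF, rt → 40 °C
Reagents that add atoms: methylzinc chloride, C[Zn]Cl
Why: Negishi coupling: zerovalent palladium inserts into the electron-poor dienyl triflate and the methylzinc reagent transfers the C4 methyl without touching the ketone or the silyl enol ether; no stereocentre is affected.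

Step 5
Reactants: 7 (8aR)-3-methoxy-4,8a-dimethyl-7-(triisopropylsilyloxy)-8,8a-dihydronaphthalen-1(5H)-one
Product: 9 (4aS)-1,4a-dimethyl-6-(triisopropylsilyloxy)-5,8-dihydronaphthalen-2(4aH)-one, via dienyl alcohol 8 (not isolated)
Conditions: i-Bu2AlH (1.2 equiv), CH2Cl2, −78 °C; then aq. oxalic acid, THF, 0 °C
Reagents that add atoms: water, O
Why: Stork–Danheiser-type transposition: 1,2-reduction of the C1 vinylogous-ester carbonyl and mild acid ionise the new allylic alcohol to a methoxy-stabilised pentadienyl cation that takes up water at C3 and loses methanol, which removes the activating C1 oxygen and unveils the C3 ketone as a cross-conjugated dienone; the bulky silyl enol ether should survive cold oxalic acid.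

Step 6
Reactants: 9 (4aS)-1,4a-dimethyl-6-(triisopropylsilyloxy)-5,8-dihydronaphthalen-2(4aH)-one
Product: 10 (4aR)-1,4a-dimethyl-6-(triisopropylsilyloxy)-4,4a,5,8-tetrahydronaphthalen-2(3H)-one
Conditions: H2 (1 atm), RhCl(PPh3)3 (5 mol %), benzene–EtOH, rt
Reagents that add atoms: none
Why: Homogeneous hydrogenation with RhCl(PPh3)3 reduces only the disubstituted C1=C2 alkene of a cross-conjugated 1,4-dien-3-one and leaves the tetrasubstituted enone alkene and the trisubstituted silyl enol ether, as in the steroid series.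

Step 7
Reactants: 10 (4aR)-1,4a-dimethyl-6-(triisopropylsilyloxy)-4,4a,5,8-tetrahydronaphthalen-2(3H)-one
Product: 12 (1S,4aR,8aR)-1-hydroxy-1,4a-dimethyl-6-(triisopropylsilyloxy)-3,4,4a,5,8,8a-hexahydronaphthalen-2(1H)-one, via lithium enolate 11 (not isolated)
Conditions: Li (2.1 equiv), t-BuOH (1.0 equiv), NH3–THF, −78 °C; NH3 removed; then 2-(phenylsulfonyl)-3-phenyloxaziridine (1.3 equiv), THF, −78 °C; then H2O
Reagents that add atoms: 2-(phenylsulfonyl)-3-phenyloxaziridine, O=S(=O)(N1OC1c1ccccc1)c1ccccc1
Why: Birch reduction with enolate trapping: protonation at C5 occurs axially to give the trans-fused decalin, and the regiodefined C3–C4 lithium enolate is hydroxylated by the N-sulfonyloxaziridine on the face opposite to the axial C10 methyl (1,3-diaxial shielding of the other face), which sets C4 with the hydroxyl trans to that methyl; the silyl enol ether is inert to both stages.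

Step 8
Reactants: 12 (1S,4aR,8aR)-1-hydroxy-1,4a-dimethyl-6-(triisopropylsilyloxy)-3,4,4a,5,8,8a-hexahydronaphthalen-2(1H)-one
Product: 13 (1S,2S,4aR,8aR)-1,4a-dimethyl-6-(triisopropylsilyloxy)-1,2,3,4,4a,5,8,8a-octahydronaphthalene-1,2-diol
Conditions: NaBH4, MeOH, −20 → 0 °C
Reagents that add atoms: none
Why: Borohydride reduction of the α-hydroxy ketone: hydride adds axially at C3 from the face opposite to the axial C4 methyl, so the C3 alcohol is equatorial and trans to the C4 hydroxyl, as in 4,4-disubstituted 3-keto decalins and steroids.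

Step 9
Reactants: 13 (1S,2S,4aR,8aR)-1,4a-dimethyl-6-(triisopropylsilyloxy)-1,2,3,4,4a,5,8,8a-octahydronaphthalene-1,2-diol; 14 (R)-2-methylbutanoic acid
Product: 15 (1S,2S,4aR,8aR)-1-hydroxy-1,4a-dimethyl-6-(triisopropylsilyloxy)-1,2,3,4,4a,5,8,8a-octahydronaphthalen-2-yl (2R)-2-methylbutanoate
Conditions: DCC (1.2 equiv), DMAP (0.1 equiv), CH2Cl2, 0 °C → rt
Reagents that add atoms: none
Why: Steglich esterification: only the secondary C3 alcohol is acylated, the tertiary one being inert under carbodiimide/DMAP conditions, and the side-chain stereocentre is brought in with the acid (cold, little DMAP, to avoid its epimerisation).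

Step 10
Reactants: 15 (1S,2S,4aR,8aR)-1-hydroxy-1,4a-dimethyl-6-(triisopropylsilyloxy)-1,2,3,4,4a,5,8,8a-octahydronaphthalen-2-yl (2R)-2-methylbutanoate
Product: 16 (1S,2S,4aR,8aR)-1-acetoxy-1,4a-dimethyl-6-(triisopropylsilyloxy)-1,2,3,4,4a,5,8,8a-octahydronaphthalen-2-yl (2R)-2-methylbutanoate
Conditions: Ac2O (5 equiv), DMAP (1 equiv), Et3N (5 equiv), CH2Cl2, 40 °C
Reagents that add atoms: acetic anhydride, CC(=O)OC(C)=O
Why: DMAP-catalysed acetylation of a tertiary alcohol with acetic anhydride; without a Lewis acid the silyl enol ether and the neighbouring ester are untouched and no stereocentre changes.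

Step 11
Reactants: 16 (1S,2S,4aR,8aR)-1-acetoxy-1,4a-dimethyl-6-(triisopropylsilyloxy)-1,2,3,4,4a,5,8,8a-octahydronaphthalen-2-yl (2R)-2-methylbutanoate
Product: 17 (1S,2S,4aR,8aR)-1-acetoxy-7-(2-hydroxypropan-2-yl)-1,4a-dimethyl-6-oxodecahydronaphthalen-2-yl (2R)-2-methylbutanoate (both C7 epimers)
Conditions: acetone (3 equiv), TiCl4 (1.1 equiv), CH2Cl2, −78 °C; then H2O
Reagents that add atoms: acetone, CC(C)=O
Why: Mukaiyama aldol addition to acetone: the silyl enol ether carried from step 2 reacts only at C7, so the site of side-chain attachment is fixed by the cycloaddition; the new C7 centre is destroyed in step 12 and both epimers serve.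

Step 12
Reactants: 17 (1S,2S,4aR,8aR)-1-acetoxy-7-(2-hydroxypropan-2-yl)-1,4a-dimethyl-6-oxodecahydronaphthalen-2-yl (2R)-2-methylbutanoate
Product: 19 (1S,2S,4aR,8aR)-1-acetoxy-1,4a-dimethyl-6-oxo-7-(propan-2-ylidene)decahydronaphthalen-2-yl (2R)-2-methylbutanoate (CNP0111007.1), via tertiary mesylate 18 (not isolated)
Conditions: MsCl (1.5 equiv), Et3N (1.5 equiv), CH2Cl2, 0 °C; then DBU (2 equiv), rt
Reagents that add atoms: none
Why: Sulfonylation of the tertiary aldol hydroxyl and base-induced β-elimination (E1cB through the C8 ketone enolate) give the conjugated tetrasubstituted alkylidene ketone, and DBU brings any isopropenyl isomer into conjugation; the esters and the other stereocentres are not affected.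

**Compound list**

1 | methyl vinyl ketone | CC(=O)C=C | starting material
2 | 2-(triisopropylsilyloxy)buta-1,3-diene | C=CC(=C)O[Si](C(C)C)(C(C)C)C(C)C | intermediate
3 | 2-methoxy-5-methyl-1,4-benzoquinone | COC1=CC(=O)C(C)=CC1=O | starting material
4 | (4aR,8aS)-2-methoxy-4a-methyl-6-(triisopropylsilyloxy)-4a,5,8,8a-tetrahydronaphthalene-1,4-dione | COC1=CC(=O)[C@]2(C)CC(O[Si](C(C)C)(C(C)C)C(C)C)=CC[C@@H]2C1=O | intermediate
5 | potassium (4aR)-2-methoxy-4a-methyl-4-oxo-6-(triisopropylsilyloxy)-4,4a,5,8-tetrahydronaphthalen-1-olate | COC1=CC(=O)[C@]2(C)CC(O[Si](C(C)C)(C(C)C)C(C)C)=CCC2=C1[O-].[K+] | intermediate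
6 | (4aR)-2-methoxy-4a-methyl-4-oxo-6-(triisopropylsilyloxy)-4,4a,5,8-tetrahydronaphthalen-1-yl trifluoromethanesulfonate | COC1=CC(=O)[C@]2(C)CC(O[Si](C(C)C)(C(C)C)C(C)C)=CCC2=C1OS(=O)(=O)C(F)(F)F | intermediate
7 | (8aR)-3-methoxy-4,8a-dimethyl-7-(triisopropylsilyloxy)-8,8a-dihydronaphthalen-1(5H)-one | COC1=CC(=O)[C@]2(C)CC(O[Si](C(C)C)(C(C)C)C(C)C)=CCC2=C1C | intermediate
8 | (8aR)-3-methoxy-4,8a-dimethyl-7-(triisopropylsilyloxy)-1,5,8,8a-tetrahydronaphthalen-1-ol (both C1 epimers) | COC1=CC(O)[C@]2(C)CC(O[Si](C(C)C)(C(C)C)C(C)C)=CCC2=C1C | intermediate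
9 | (4aS)-1,4a-dimethyl-6-(triisopropylsilyloxy)-5,8-dihydronaphthalen-2(4aH)-one | O=C1C=C[C@]2(C)CC(O[Si](C(C)C)(C(C)C)C(C)C)=CCC2=C1C | intermediate
10 | (4aR)-1,4a-dimethyl-6-(triisopropylsilyloxy)-4,4a,5,8-tetrahydronaphthalen-2(3H)-one | O=C1CC[C@]2(C)CC(O[Si](C(C)C)(C(C)C)C(C)C)=CCC2=C1C | intermediate
11 | lithium (4aR,8aR)-1,4a-dimethyl-6-(triisopropylsilyloxy)-3,4,4a,5,8,8a-hexahydronaphthalen-2-olate (trans-fused) | CC1=C([O-])CC[C@]2(C)CC(O[Si](C(C)C)(C(C)C)C(C)C)=CC[C@@H]12.[Li+] | intermediate
12 | (1S,4aR,8aR)-1-hydroxy-1,4a-dimethyl-6-(triisopropylsilyloxy)-3,4,4a,5,8,8a-hexahydronaphthalen-2(1H)-one | O=C1CC[C@]2(C)CC(O[Si](C(C)C)(C(C)C)C(C)C)=CC[C@H]2[C@]1(C)O | intermediate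
13 | (1S,2S,4aR,8aR)-1,4a-dimethyl-6-(triisopropylsilyloxy)-1,2,3,4,4a,5,8,8a-octahydronaphthalene-1,2-diol | O[C@H]1CC[C@]2(C)CC(O[Si](C(C)C)(C(C)C)C(C)C)=CC[C@H]2[C@]1(C)O | intermediate
14 | (R)-2-methylbutanoic acid | CC[C@@H](C)C(=O)O | starting material
15 | (1S,2S,4aR,8aR)-1-hydroxy-1,4a-dimethyl-6-(triisopropylsilyloxy)-1,2,3,4,4a,5,8,8a-octahydronaphthalen-2-yl (2R)-2-methylbutanoate | CC[C@@H](C)C(=O)O[C@H]1CC[C@]2(C)CC(O[Si](C(C)C)(C(C)C)C(C)C)=CC[C@H]2[C@]1(C)O | intermediate
16 | (1S,2S,4aR,8aR)-1-acetoxy-1,4a-dimethyl-6-(triisopropylsilyloxy)-1,2,3,4,4a,5,8,8a-octahydronaphthalen-2-yl (2R)-2-methylbutanoate | CC[C@@H](C)C(=O)O[C@H]1CC[C@]2(C)CC(O[Si](C(C)C)(C(C)C)C(C)C)=CC[C@H]2[C@]1(C)OC(C)=O | intermediate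
17 | (1S,2S,4aR,8aR)-1-acetoxy-7-(2-hydroxypropan-2-yl)-1,4a-dimethyl-6-oxodecahydronaphthalen-2-yl (2R)-2-methylbutanoate (both C7 epimers) | CC[C@@H](C)C(=O)O[C@H]1CC[C@]2(C)CC(=O)C(C(C)(C)O)C[C@H]2[C@]1(C)OC(C)=O | intermediate
18 | methanesulfonate of 17 at the side-chain tertiary hydroxyl | CC[C@@H](C)C(=O)O[C@H]1CC[C@]2(C)CC(=O)C(C(C)(C)OS(C)(=O)=O)C[C@H]2[C@]1(C)OC(C)=O | intermediate
19 | (1S,2S,4aR,8aR)-1-acetoxy-1,4a-dimethyl-6-oxo-7-(propan-2-ylidene)decahydronaphthalen-2-yl (2R)-2-methylbutanoate | CC[C@@H](C)C(=O)O[C@H]1CC[C@]2(C)CC(=O)C(=C(C)C)C[C@H]2[C@]1(C)OC(C)=O | target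

**Totals and risks**

Total step count: 12. Longest linear sequence: 12 steps (1 → 19); 3 and 14 enter as purchased fragments.

Steps most likely to fail:

Step 2. What may go wrong: poor enantioface discrimination, slow cycloaddition at the trisubstituted quinone alkene, or leakage of regiocontrol through one-point binding of the catalyst at the vinylogous-ester carbonyl. Fallback (resolution in place of asymmetric catalysis), setting out from 2 and 3 and returning at 4: the two are combined without a chiral catalyst (toluene, 90 °C, or SnCl4, CH2Cl2, −78 °C, which chelates like the titanium catalyst) to give the racemic cis-fused cycloadduct F1 with the same regiochemistry. Preparative chromatography on a chiral stationary phase (amylose carbamate, CO2/MeOH) separates it into 4 and the (4aS,8aR) antipode F2, which is set aside.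

Step 7. What may go wrong: reduction past the enolate stage, consumption of the oxaziridine by the alkoxide present, or loss of facial control in the C–O bond formation. Fallback (oxygen introduced in a separate, equilibrating step), setting out from 10 and returning at 12: the same Li/NH3 reduction is quenched with NH4Cl to give, through 11, the trans-fused methyl ketone F3. KOt-Bu, O2 and P(OEt)3 in THF/t-BuOH at −20 °C then hydroxylate the more substituted α-carbon through the thermodynamic enolate, again anti to the angular methyl, to give 12.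

Step 11. What may go wrong: low reactivity of the hindered silyl enol ether toward a ketone electrophile, retro-aldol cleavage on work-up, or Lewis-acid ionisation of the tertiary acetate. Fallback (base-mediated aldol of the free ketone, no Lewis acid), setting out from 16 and returning at 17: Bu4NF/AcOH in THF at 0 °C gives the free ketone F4. LiN(SiMe3)2 (1.05 equiv, THF, −78 °C) deprotonates it kinetically at C7 (C9 is neopentyl and shielded by the angular methyl; the ester α-hydrogens are less acidic and hindered) to the lithium enolate F5, which adds to acetone at −78 °C (cold AcOH quench) to give 17.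

Further compounds
F1 | step 2 | racemic cis-2-methoxy-4a-methyl-6-(triisopropylsilyloxy)-4a,5,8,8a-tetrahydronaphthalene-1,4-dione (both enantiomers) | COC1=CC(=O)[C@]2(C)CC(O[Si](C(C)C)(C(C)C)C(C)C)=CC[C@@H]2C1=O.COC1=CC(=O)[C@@]2(C)CC(O[Si](C(C)C)(C(C)C)C(C)C)=CC[C@H]2C1=O
F2 | step 2 | (4aS,8aR)-2-methoxy-4a-methyl-6-(triisopropylsilyloxy)-4a,5,8,8a-tetrahydronaphthalene-1,4-dione | COC1=CC(=O)[C@@]2(C)CC(O[Si](C(C)C)(C(C)C)C(C)C)=CC[C@H]2C1=O
F3 | step 7 | (1S,4aR,8aS)-1,4a-dimethyl-6-(triisopropylsilyloxy)-3,4,4a,5,8,8a-hexahydronaphthalen-2(1H)-one (trans-fused; the C1 epimer serves equally) | O=C1CC[C@]2(C)CC(O[Si](C(C)C)(C(C)C)C(C)C)=CC[C@H]2[C@@H]1C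
F4 | step 11 | (1S,2S,4aR,8aR)-1-acetoxy-1,4a-dimethyl-6-oxodecahydronaphthalen-2-yl (2R)-2-methylbutanoate | CC[C@@H](C)C(=O)O[C@H]1CC[C@]2(C)CC(=O)CC[C@H]2[C@]1(C)OC(C)=O
F5 | step 11 | lithium enolate of F4 (C7=C8 enolate) | CC[C@@H](C)C(=O)O[C@H]1CC[C@]2(C)CC([O-])=CC[C@H]2[C@]1(C)OC(C)=O.[Li+]
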